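**Retrosynthetic overview** (germacrane numbering: C1 furanone C=O, C2 furanone CH, C3 furanone O–C=, C4/C5 the Z-alkene, C6 CH–O(acyl), C7, C8 lactone CH–O, C9 CH2, C10 quaternary C–O, C11–C13 the α-methylene lactone; ring A = 3(2H)-furanone, ring B = ten-membered carbocycle C1–C10, ring C = γ-lactone)
1. The C6 ester is cut last (Yamaguchi; (2S,3S)-epoxyangelic acid from a Sharpless epoxidation of angelyl alcohol), which leaves the tricyclic C6 alcohol 27.
2. Rings A and B are cut together: ring A (O–C3=C2–C1(=O)–C10) is the (3+2) adduct of a C2–C1(O)–C10 oxyallyl cation and the C3=O of an N,N-dimethylcarboxamide, giving the acyclic α,α′-dibromo ketone/Z-enamide 24.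
3. Enabling feature: the ring-A oxygen bridges C3 and C10 of ring B, so uniting an oxyallyl unit and an amide that sit at the two ends of one chain closes A and B at once; the trans-fused ring C and the Z-C4=C5 alkene hold the chain ends together.
4. 24 comes from a terminal vinyl group as masked acetyl (Wacker, then two brominations), a Z-enamide made from an alkynamide (hydrostannation, Stille methylation), C6 from transfer hydrogenation of an ynone, and C7/C8 with ring C from an Evans syn-aldol/lactonisation.
5. Order of ring formation: ring C (step 4), then rings A and B together (step 15).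

Key step: step 15

Remark on the chemistry: aldehyde 4 is used as the racemate because its methyl-bearing carbon (C10) becomes trigonal in step 15, so 8–24 are carried as both C10 epimers and their SMILES carry no descriptor there; N,N-dimethylprop-2-ynamide 11 is taken as purchasable.

**Step 1**
Reactants: 1 (E)-but-2-en-1-ol; 2 triethyl orthoacetate
Product: 3 ethyl 3-methylpent-4-enoate
Conditions: EtCO2H (cat.), 140 °C, EtOH distilled off
Reagents that add atoms: none
Why: Johnson–Claisen rearrangement of the crotyl ketene acetal should give the γ,δ-unsaturated ester with the branching methyl; the racemic centre is erased later.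

**Step 2**
Reactants: 3 ethyl 3-methylpent-4-enoate
Product: 4 3-methylpent-4-enal
Conditions: iBu2AlH, CH2Cl2, −78 °C; aq. potassium sodium tartrate; used as a dried solution
Reagents that add atoms: none
Why: Partial reduction of the ester through the stable aluminium hemiacetal at −78 °C should stop at the aldehyde.

**Step 3**
Reactants: 5 (4R)-4-benzyl-1,3-oxazolidin-2-one; 6 methyl 4-chloro-4-oxobutanoate
Product: 7 succinate imide
Conditions: n-BuLi, THF, −78 °C; then 6, −78 to 0 °C
Reagents that add atoms: none
Why: N-acylation of the lithiated oxazolidinone (Evans imide formation) should occur at the acid chloride and not at the methyl ester.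

**Step 4**
Reactants: 7 succinate imide; 4 3-methylpent-4-enal
Product: 9 lactone imide, via syn-aldol adduct 8 (not isolated)
Conditions: Bu2BOTf, iPr2NEt, CH2Cl2, 0 °C; 4, −78 to 0 °C; pH 7 buffer, MeOH, H2O2; then p-TsOH·H2O (cat.), CH2Cl2, rt
Reagents that add atoms: none
Why: Evans syn-aldol reaction: the Z-boron enolate of the imide (the ester is not enolised) should add through a chair transition state on the face away from the benzyl group, setting C7 (R) and C8 (S), and acid then closes ring C, the syn-aldol relation becoming the trans ring fusion.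

**Step 5**
Reactants: 9 lactone imide
Product: 10 (2S,3R)-2-(2-methylbut-3-en-1-yl)-5-oxooxolane-3-carboxylic acid
Conditions: LiOH, H2O2, THF/H2O, 0 °C; Na2SO3; then 1 M HCl to pH 2, rt
Reagents that add atoms: hydrogen peroxide (as LiOOH), OO
Why: Hydroperoxide should cleave the exocyclic imide carbonyl selectively (auxiliary removal), and acidification recloses any opened γ-lactone; C7 and C8 are not touched.

**Step 6**
Reactants: 10 lactone acid; 11 N,N-dimethylprop-2-ynamide
Product: 13 ynone, via acid chloride 12 (not isolated)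
Conditions: (COCl)2, DMF (cat.), CH2Cl2, 0 °C to rt; separately 11, LiN(SiMe3)2, THF, −78 °C, then ZnCl2; combine, Pd(PPh3)4 (5 mol%), THF, 0 °C
Reagents that add atoms: none
Why: Negishi acylation of the alkynylzinc with the acid chloride under zerovalent palladium catalysis should form C5–C6 without touching the lactone; C7 is now α to a ketone but the trans arrangement is the stable one.

**Step 7**
Reactants: 13 ynone
Product: 14 (R)-propargylic alcohol
Conditions: Ru(p-cymene)[(R,R)-TsNCH(Ph)CH(Ph)NH] (5 mol%), 2-propanol, rt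
Reagents that add atoms: none
Why: Noyori asymmetric transfer hydrogenation of an alkynyl ketone is catalyst-controlled, the alkynyl group taking the place of aryl, so the (R,R) catalyst should give the C6 carbinol with the spatial arrangement of the target while alkene, lactone and amide stay intact.

**Step 8**
Reactants: 14 (R)-propargylic alcohol
Product: 15 triisopropylsilyl ether
Conditions: iPr3SiOTf, 2,6-lutidine, CH2Cl2, −78 to 0 °C
Reagents that add atoms: triisopropylsilyl triflate, CC(C)[Si](C(C)C)(C(C)C)OS(=O)(=O)C(F)(F)F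
Why: Silylation with the silyl triflate should protect the hindered C6 alcohol with a group that resists HBr and makes O6 a poor nucleophile in step 15.

**Step 9**
Reactants: 15 triisopropylsilyl ether
Product: 16 (E)-α-stannyl enamide
Conditions: Bu3SnH (slow addition), Pd(PPh3)4 (3 mol%), THF, 0 °C to rt
Reagents that add atoms: tributyltin hydride, CCCC[SnH](CCCC)CCCC
Why: Palladium-catalysed syn-hydrostannation of a 2-ynamide should place tin on the α-carbon C4, away from the silyloxy-bearing C6, so that C6 and the amide carbonyl end up cis on the alkene.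

**Step 10**
Reactants: 16 (E)-α-stannyl enamide
Product: 17 (Z)-enamide
Conditions: MeI, Pd2(dba)3 (5 mol%), tri(2-furyl)phosphine, copper iodide CuI (10 mol%), DMF, 50 °C
Reagents that add atoms: iodomethane, CI
Why: Stille coupling with iodomethane should replace tin by methyl with retention, giving the Z-trisubstituted C4=C5 alkene of the target.

**Step 11**
Reactants: 17 (Z)-enamide
Product: 20 α-methylene lactone, via Mannich base 18 (not isolated), via ammonium iodide 19 (not isolated)
Conditions: LiN(iPr)2, THF, −78 °C; [Me2N=CH2]I, −78 °C to rt; crude amine, MeI, MeOH, rt; NaHCO3 (aq.), CH2Cl2, rt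
Reagents that add atoms: dimethyl(methylidene)ammonium iodide, C=[N+](C)C.[I-]
Why: Eschenmoser methylenation: the lactone is the only carbonyl with an α-hydrogen, so its enolate should undergo the Mannich reaction, and quaternisation followed by E1cB elimination gives the exocyclic methylene.

**Step 12**
Reactants: 20 α-methylene lactone
Product: 21 methyl ketone
Conditions: PdCl2 (10 mol%), CuCl, O2 (1 atm), DMF/H2O 7:1, rt
Reagents that add atoms: water, O
Why: Tsuji–Wacker oxidation should be selective for the monosubstituted alkene (Markovnikov hydroxypalladation) over the trisubstituted enamide and the 1,1-disubstituted acrylate-type alkene.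

**Step 13**
Reactants: 21 methyl ketone
Product: 22 tertiary α-bromo ketone
Conditions: pyrrolidone hydrotribromide (1.05 equiv), THF, 0 °C to rt
Reagents that add atoms: pyrrolidone hydrotribromide, O=C1CCCN1.O=C1CCCN1.O=C1CCCN1.Br.BrBr
Why: Acid-mediated α-bromination through the more substituted enol should place bromine on tertiary C10, the tribromide complex being a mild bromine source known to spare C=C bonds.

**Step 14**
Reactants: 22 tertiary α-bromo ketone
Product: 24 α,α′-dibromo ketone, via silyl enol ether 23 (not isolated)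
Conditions: Me3SiOTf, Et3N, CH2Cl2, 0 °C; pentane, filtration; then NBS, NaHCO3, THF, −78 to 0 °C
Reagents that add atoms: N-bromosuccinimide, O=C1CCC(=O)N1Br
Why: Soft enolisation can only go toward the methyl group because C10 carries no hydrogen, and bromination of the silyl enol ether at its terminus should give the primary bromide.

**Step 15**
Reactants: 24 α,α′-dibromo ketone
Product: 26 tricyclic silyl ether, via aminal 25 (not isolated)
Conditions: Fe2(CO)9 (2 equiv), benzene, 40 °C, dark, argon, syringe-pump addition of 24 to about 0.002 M; then SiO2, EtOAc, air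
Reagents that add atoms: none
Why: Proposed new method: zerovalent iron reduces 24 to a bromo iron enolate that ionises at tertiary C10 (both C10 epimers give the same planar cation) to the 2-oxyallyl cation C2–C1(O[Fe])–C10; the tethered amide oxygen adds to C10 (O–C10) and the iron enolate carbon C2 then adds to the O-alkyl imidate carbon C3 (C2–C3) to give aminal 25, which loses Me2NH. The closest known reaction type is the intermolecular Fe2(CO)9-mediated (3+2) annulation of α,α′-dibromo ketones, tertiary/primary ones included, with N,N-dimethylcarboxamides to 3(2H)-furanones; its intramolecular, ring-forming use is the new element. Ring A closes by this stepwise (3+2) annulation (O-capture, then five-ring C–C collapse of the 1,5-zwitterion), and ring B closes in the same C2–C3 bond formation as a transannular closure across the nine-membered imidate ring made by the O–C10 bond. The new stereocentre C10 is controlled by the trans-fused ring C and the Z-alkene: ring C holds C6 and C9 anticlinal, the alkene holds C3 and C6 cis, and only attack on the C10 face that leaves ring C on the outer side of the nearly extended C6–C9 bridge should bring C2 within reach of C3, whereas O-capture on the other face cannot close and is expected to revert to the cation. The step needs (a) O-attack at C10 and not at C2, secured by the tertiary terminus carrying the charge, (b) C–C and not C–O collapse, secured by the carbon-nucleophilic iron enolate, (c) capture by the amide and not by O6, secured by the bulky iPr3Si group, and (d) ring closure before proton loss or intermolecular reaction, secured by high dilution and the preorganisation just named.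

**Step 16**
Reactants: 26 tricyclic silyl ether
Product: 27 tricyclic C6 alcohol
Conditions: HF·pyridine, pyridine, THF, 0 °C to rt
Reagents that add atoms: none
Why: Fluoride-mediated desilylation under buffered acidic conditions should spare the furanone and the α-methylene lactone and avoid base-induced lactone migration to O6.

**Step 17**
Reactants: 28 angelic acid
Product: 29 (2Z)-2-methylbut-2-en-1-ol
Conditions: LiAlH4, Et2O, 0 °C to rt; aq. NaOH work-up
Reagents that add atoms: none
Why: Hydride reduction of the acid should give the allylic alcohol without changing the Z-alkene geometry.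

**Step 18**
Reactants: 29 (2Z)-2-methylbut-2-en-1-ol
Product: 30 [(2R,3S)-2,3-dimethyloxiran-2-yl]methanol
Conditions: Ti(OiPr)4 (10 mol%), D-(−)-diisopropyl tartrate (12 mol%), tBuOOH, 4 Å molecular sieves, CH2Cl2, −20 °C
Reagents that add atoms: tert-butyl hydroperoxide, CC(C)(C)OO
Why: Sharpless asymmetric epoxidation with the D-(−)-tartrate should deliver oxygen to the alkene face that gives the (2R,3S)-epoxy alcohol, both epoxide stereocentres being set here.

**Step 19**
Reactants: 30 epoxy alcohol
Product: 31 (2S,3S)-2,3-dimethyloxirane-2-carboxylic acid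
Conditions: RuCl3 (cat.), NaIO4, EtOAc/MeCN/H2O, rt
Reagents that add atoms: sodium periodate, [Na+].[O-]I(=O)(=O)=O; water, O
Why: Ruthenium tetroxide oxidation of the primary alcohol to the acid should leave the epoxide intact, the change of the C2 descriptor being one of priority only.

**Step 20**
Reactants: 27 tricyclic C6 alcohol; 31 epoxy acid
Product: 33 target CNP0258430.4, via mixed anhydride 32 (not isolated)
Conditions: 31, 2,4,6-Cl3C6H2COCl, Et3N, THF, rt; then 27, DMAP, toluene, rt
Reagents that add atoms: none
Why: Yamaguchi esterification through the mixed anhydride and the acylpyridinium should acylate the hindered C6 alcohol without opening the epoxide or touching any stereocentre.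

**Compound list**
1 | (E)-but-2-en-1-ol | C/C=C/CO | starting material
2 | triethyl orthoacetate | CC(OCC)(OCC)OCC | starting material
3 | ethyl 3-methylpent-4-enoate (racemic) | CCOC(=O)CC(C)C=C | intermediate
4 | 3-methylpent-4-enal (racemic) | O=CCC(C)C=C | intermediate
5 | (4R)-4-benzyl-1,3-oxazolidin-2-one | O=C1N[C@H](Cc2ccccc2)CO1 | starting material
6 | methyl 4-chloro-4-oxobutanoate | COC(=O)CCC(=O)Cl | starting material
7 | methyl 4-[(4R)-4-benzyl-2-oxo-1,3-oxazolidin-3-yl]-4-oxobutanoate | COC(=O)CCC(=O)N1[C@H](Cc2ccccc2)COC1=O | intermediate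
8 | (4R)-4-benzyl-3-[(2R,3S)-3-hydroxy-2-(2-methoxy-2-oxoethyl)-5-methylhept-6-enoyl]-1,3-oxazolidin-2-one (C10 epimers) | COC(=O)C[C@@H](C(=O)N1[C@H](Cc2ccccc2)COC1=O)[C@@H](O)CC(C)C=C | intermediate
9 | (4R)-4-benzyl-3-{[(2S,3R)-2-(2-methylbut-3-en-1-yl)-5-oxooxolan-3-yl]carbonyl}-1,3-oxazolidin-2-one (trans-lactone, C10 epimers) | O=C1O[C@@H](CC(C)C=C)[C@H](C(=O)N2[C@H](Cc3ccccc3)COC2=O)C1 | intermediate
10 | (2S,3R)-2-(2-methylbut-3-en-1-yl)-5-oxooxolane-3-carboxylic acid | O=C1O[C@@H](CC(C)C=C)[C@H](C(=O)O)C1 | intermediate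
11 | N,N-dimethylprop-2-ynamide | C#CC(=O)N(C)C | starting material
12 | (2S,3R)-2-(2-methylbut-3-en-1-yl)-5-oxooxolane-3-carbonyl chloride | O=C1O[C@@H](CC(C)C=C)[C@H](C(=O)Cl)C1 | intermediate
13 | N,N-dimethyl-4-[(2S,3R)-2-(2-methylbut-3-en-1-yl)-5-oxooxolan-3-yl]-4-oxobut-2-ynamide | O=C1O[C@@H](CC(C)C=C)[C@H](C(=O)C#CC(=O)N(C)C)C1 | intermediate
14 | (4R)-4-hydroxy-N,N-dimethyl-4-[(2S,3S)-2-(2-methylbut-3-en-1-yl)-5-oxooxolan-3-yl]but-2-ynamide (C6 carbinol, arrangement as in 33) | O=C1O[C@@H](CC(C)C=C)[C@H]([C@@H](O)C#CC(=O)N(C)C)C1 | intermediate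
15 | (4R)-N,N-dimethyl-4-[(2S,3R)-2-(2-methylbut-3-en-1-yl)-5-oxooxolan-3-yl]-4-[(triisopropylsilyl)oxy]but-2-ynamide | O=C1O[C@@H](CC(C)C=C)[C@H]([C@@H](O[Si](C(C)C)(C(C)C)C(C)C)C#CC(=O)N(C)C)C1 | intermediate
16 | (2E,4R)-N,N-dimethyl-4-[(2S,3R)-2-(2-methylbut-3-en-1-yl)-5-oxooxolan-3-yl]-2-(tributylstannyl)-4-[(triisopropylsilyl)oxy]but-2-enamide | O=C1O[C@@H](CC(C)C=C)[C@H]([C@@H](O[Si](C(C)C)(C(C)C)C(C)C)/C=C(\C(=O)N(C)C)[Sn](CCCC)(CCCC)CCCC)C1 | intermediate
17 | (2Z,4S)-N,N,2-trimethyl-4-[(2S,3R)-2-(2-methylbut-3-en-1-yl)-5-oxooxolan-3-yl]-4-[(triisopropylsilyl)oxy]but-2-enamide | O=C1O[C@@H](CC(C)C=C)[C@H]([C@@H](O[Si](C(C)C)(C(C)C)C(C)C)/C=C(C)\C(=O)N(C)C)C1 | intermediate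
18 | Mannich base: 17 with CH2NMe2 on the lactone α-carbon C11 (C11 epimers) | CN(C)CC1C(=O)O[C@@H](CC(C)C=C)[C@@H]1[C@@H](O[Si](C(C)C)(C(C)C)C(C)C)/C=C(C)\C(=O)N(C)C | intermediate
19 | trimethylammonium iodide of 18 | C[N+](C)(C)CC1C(=O)O[C@@H](CC(C)C=C)[C@@H]1[C@@H](O[Si](C(C)C)(C(C)C)C(C)C)/C=C(C)\C(=O)N(C)C.[I-] | intermediate
20 | (2Z,4S)-N,N,2-trimethyl-4-[(2S,3R)-4-methylidene-2-(2-methylbut-3-en-1-yl)-5-oxooxolan-3-yl]-4-[(triisopropylsilyl)oxy]but-2-enamide | C=C1C(=O)O[C@@H](CC(C)C=C)[C@@H]1[C@@H](O[Si](C(C)C)(C(C)C)C(C)C)/C=C(C)\C(=O)N(C)C | intermediate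
21 | (2Z,4S)-N,N,2-trimethyl-4-[(2S,3R)-4-methylidene-2-(2-methyl-3-oxobutyl)-5-oxooxolan-3-yl]-4-[(triisopropylsilyl)oxy]but-2-enamide | C=C1C(=O)O[C@@H](CC(C)C(C)=O)[C@@H]1[C@@H](O[Si](C(C)C)(C(C)C)C(C)C)/C=C(C)\C(=O)N(C)C | intermediate
22 | the 2-(2-bromo-2-methyl-3-oxobutyl) analogue of 21 (bromine on C10) | C=C1C(=O)O[C@@H](CC(C)(Br)C(C)=O)[C@@H]1[C@@H](O[Si](C(C)C)(C(C)C)C(C)C)/C=C(C)\C(=O)N(C)C | intermediate
23 | 2-(trimethylsilyloxy)allyl bromide: terminal silyl enol ether of 22 | C=C1C(=O)O[C@@H](CC(C)(Br)C(=C)O[Si](C)(C)C)[C@@H]1[C@@H](O[Si](C(C)C)(C(C)C)C(C)C)/C=C(C)\C(=O)N(C)C | intermediate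
24 | the 2-(2,4-dibromo-2-methyl-3-oxobutyl) analogue of 21 (bromine on C10 and C2) | C=C1C(=O)O[C@@H](CC(C)(Br)C(=O)CBr)[C@@H]1[C@@H](O[Si](C(C)C)(C(C)C)C(C)C)/C=C(C)\C(=O)N(C)C | intermediate
25 | aminal cycloadduct: 26 with C2H2 and NMe2 on C3 (2-dimethylamino-dihydrofuran-3-one) | C=C1C(=O)O[C@H]2C[C@@]3(C)OC(CC3=O)(N(C)C)/C(C)=C\[C@H](O[Si](C(C)C)(C(C)C)C(C)C)[C@H]12 | intermediate
26 | 6-O-triisopropylsilyl ether of the tricyclic core (6S,7R,8S,10R; 4Z) | C=C1C(=O)O[C@H]2C[C@@]3(C)OC(=CC3=O)/C(C)=C\[C@H](O[Si](C(C)C)(C(C)C)C(C)C)[C@H]12 | intermediate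
27 | tricyclic core with free C6–OH (all centres arranged as in 33) | C=C1C(=O)O[C@H]2C[C@@]3(C)OC(=CC3=O)/C(C)=C\[C@H](O)[C@H]12 | intermediate
28 | angelic acid, (2Z)-2-methylbut-2-enoic acid | C/C=C(/C)C(=O)O | starting material
29 | (2Z)-2-methylbut-2-en-1-ol | C/C=C(/C)CO | intermediate
30 | [(2R,3S)-2,3-dimethyloxiran-2-yl]methanol | OC[C@@]1(C)O[C@H]1C | intermediate
31 | (2S,3S)-2,3-dimethyloxirane-2-carboxylic acid | OC(=O)[C@@]1(C)O[C@H]1C | intermediate
32 | mixed anhydride of 31 with 2,4,6-trichlorobenzoic acid | O=C(OC(=O)c1c(Cl)cc(Cl)cc1Cl)[C@@]1(C)O[C@H]1C | intermediate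
33 | CNP0258430.4 | C=C1C(=O)O[C@H]2C[C@@]3(C)OC(=CC3=O)/C(C)=C\[C@H](OC(=O)[C@@]4(C)O[C@H]4C)[C@H]12 | target

**Total step count:** 20. **Longest linear sequence:** 16 steps (1, 2, 4–16, 20).

**Steps most likely to fail**

Step 15 (proposed new method). What may go wrong: the iron-bound oxyallyl cation loses a proton toward C9 or the C10 methyl, is reduced, or meets a second molecule before the tethered amide reaches C10; discrimination between the two faces of C10 may also be insufficient. Fallback with known chemistry, setting out from 10 and coming back at 27: the two bonds are made by the established intermolecular annulation and ring B is closed separately by a Nozaki–Hiyama–Kishi reaction. Acid 10 is reduced through its isobutyl mixed anhydride with NaBH4 to the primary alcohol F1, silylated (tBuPh2SiCl, imidazole) to the silyl ether F2, methylenated as in step 11 to the methylidene lactone F3, oxidised as in step 12 to the methyl ketone F4 and brominated twice with pyrrolidone hydrotribromide to the dibromo ketone F5. The known (2Z)-3-iodo-2-methylprop-2-en-1-ol is oxidised (CrO3, H2SO4, acetone) to the iodo acid F6 and coupled with Me2NH to the iodo amide F7. F5 and an excess of F7 with Fe2(CO)9 in benzene should give the iodoalkenyl furanone F8 as both C10 epimers. Desilylation with HF·pyridine to the alcohol F9, Dess–Martin oxidation to the aldehyde F10 and ring closure with CrCl2 and catalytic NiCl2 in DMSO at high dilution form C5–C6 and should give 27 after separation from its C6 and C10 diastereomers.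

Step 14. What may go wrong: the 2-silyloxyallyl tertiary bromide ionises or loses HBr during silylation, or bromination is not confined to the enol ether. Fallback setting out from 21 and coming back at 24 (it replaces steps 13 and 14): the order of the brominations is reversed so that no silyloxyallyl bromide is formed. Kinetic deprotonation of 21 at the methyl group (LiN(SiMe3)2, Me3SiCl, THF, −78 °C) gives the terminal silyl enol ether F11, NBS converts it into the bromomethyl ketone F12, and acid-mediated bromination with pyrrolidone hydrotribromide should then go to the more substituted position C10 to give 24.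

Step 7. What may go wrong: conjugate addition of 2-propanol or hydride to the doubly activated alkyne, or erosion of catalyst control by the C7 stereocentre. Fallback setting out from 10 and coming back at 14: C6 is set by addition to an aldehyde instead of reduction of a ketone. Acid chloride 12 is reduced with LiAlH(OtBu)3 at −78 °C to the aldehyde F13, and 11 is added under zinc–ProPhenol catalysis (Me2Zn, the ProPhenol enantiomer that gives the (R)-carbinol), a catalyst-controlled alkynylation known for propiolic acid derivatives.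

**Further compounds**
F1 | step 15 | (4S,5S)-4-(hydroxymethyl)-5-(2-methylbut-3-en-1-yl)oxolan-2-one (C10 epimers) | O=C1O[C@@H](CC(C)C=C)[C@H](CO)C1
F2 | step 15 | tert-butyldiphenylsilyl ether of F1 | O=C1O[C@@H](CC(C)C=C)[C@H](CO[Si](c2ccccc2)(c2ccccc2)C(C)(C)C)C1
F3 | step 15 | 3-methylidene lactone from F2 | C=C1C(=O)O[C@@H](CC(C)C=C)[C@@H]1CO[Si](c1ccccc1)(c1ccccc1)C(C)(C)C
F4 | step 15 | methyl ketone from F3 | C=C1C(=O)O[C@@H](CC(C)C(C)=O)[C@@H]1CO[Si](c1ccccc1)(c1ccccc1)C(C)(C)C
F5 | step 15 | α,α′-dibromo ketone from F4 | C=C1C(=O)O[C@@H](CC(C)(Br)C(=O)CBr)[C@@H]1CO[Si](c1ccccc1)(c1ccccc1)C(C)(C)C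
F6 | step 15 | (2Z)-3-iodo-2-methylprop-2-enoic acid | OC(=O)/C(C)=C\I
F7 | step 15 | (2Z)-3-iodo-N,N,2-trimethylprop-2-enamide | CN(C)C(=O)/C(C)=C\I
F8 | step 15 | 5-[(1Z)-1-iodoprop-1-en-2-yl]-2-methyl-3(2H)-furanone attached through C2 to the silyl-protected lactone (C10 epimers) | C=C1C(=O)O[C@@H](CC2(C)OC(=CC2=O)/C(C)=C\I)[C@@H]1CO[Si](c1ccccc1)(c1ccccc1)C(C)(C)C
F9 | step 15 | primary alcohol from F8 | C=C1C(=O)O[C@@H](CC2(C)OC(=CC2=O)/C(C)=C\I)[C@@H]1CO
F10 | step 15 | aldehyde from F9 | C=C1C(=O)O[C@@H](CC2(C)OC(=CC2=O)/C(C)=C\I)[C@@H]1C=O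
F11 | step 14 | terminal trimethylsilyl enol ether of 21 | C=C1C(=O)O[C@@H](CC(C)C(=C)O[Si](C)(C)C)[C@@H]1[C@@H](O[Si](C(C)C)(C(C)C)C(C)C)/C=C(C)\C(=O)N(C)C
F12 | step 14 | bromomethyl ketone from F11 | C=C1C(=O)O[C@@H](CC(C)C(=O)CBr)[C@@H]1[C@@H](O[Si](C(C)C)(C(C)C)C(C)C)/C=C(C)\C(=O)N(C)C
F13 | step 7 | (2S,3R)-2-(2-methylbut-3-en-1-yl)-5-oxooxolane-3-carbaldehyde | O=C1O[C@@H](CC(C)C=C)[C@H](C=O)C1
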